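**Retrosynthetic overview**

1. Labdane numbering. The side chain is cut at C9–C11, and ring B is then cut at C9–C10 and C8–C7 (cycloaddition); this leaves a ring A dienol, a three-carbon alkynylboron unit (C17–C8–C9) and 4-vinylbutenolide (C11–C16).
2. Order of ring formation: ring A is bought as a chiral cyclohexenone and substituted (its C2 oxygen sets C4); ring B is closed in the key step; the butenolide ring arrives ready-made.
3. Key step: a boron-tethered intramolecular Diels–Alder reaction, followed in the same flask by rhodium-catalysed 1,6-addition of the C9–boron bond to 4-vinylbutenolide, so three components are joined around ring B.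
4. Enabling feature: the α-oriented C2 hydroxyl of ring A stands 1,3 to C10 (through C1). A C2–O–B–C9 tether therefore holds the propyne under the C10=C5–C6=C7 diene, delivers C9 to the α face of C10, and leaves at C9 the boron that makes the C9–C11 bond before the tether is lost.
5. End game: α-face hydroboration of C5=C6 sets 5α-H and 6α-OH; desilylation gives the triol.

Key step: step 10

Assumption: atoms are numbered as in labdanes (decalin C1–C10, side chain C11–C16, C17 on C8, C18/C19 on C4, C20 on C10; α is the face of the C2 oxygen, β the face of the C10 methyl), and (S)-4-(tert-butyldimethylsilyloxy)cyclohex-2-en-1-one is taken as a purchasable building block.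

**Route**

Step 1
Reactants: 1 (S)-4-(tert-butyldimethylsilyloxy)cyclohex-2-en-1-one
Product: 3 (4S,6S)-4-(tert-butyldimethylsilyloxy)-6-methylcyclohex-2-en-1-one, via lithium C6 dienolate of the enone 2 (not isolated)
Conditions: LiN(iPr)2, THF, −78 °C; MeI, −78 to −20 °C
Reagents that add atoms: iodomethane CI
Why: Kinetic deprotonation at C6 gives the cross-conjugated lithium dienolate and enolate alkylation with iodomethane should occur anti to the 4-silyloxy group (6-methyl trans), a centre that is made trigonal again in step 2 so that its configuration is not critical.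

Step 2
Reactants: 3 (4S,6S)-4-(tert-butyldimethylsilyloxy)-6-methylcyclohex-2-en-1-one
Product: 5 (4S,6R)-4-(tert-butyldimethylsilyloxy)-6-(hydroxymethyl)-6-methylcyclohex-2-en-1-one, via lithium dienolate of the 6-methyl enone 4 (not isolated)
Conditions: LiN(iPr)2, THF, −78 °C; CH2O (gas), −78 °C; AcOH, −78 °C
Reagents that add atoms: formaldehyde C=O
Why: A second kinetic enolisation at C6 followed by aldol addition to monomeric formaldehyde (enolate hydroxymethylation) should again take place anti to the 4-silyloxy group, which sets the quaternary centre (later C4) with the hydroxymethyl group trans to the oxygen and the methyl group cis, while the cold acetic acid quench guards against retro-aldol cleavage.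

Step 3
Reactants: 5 (4S,6R)-4-(tert-butyldimethylsilyloxy)-6-(hydroxymethyl)-6-methylcyclohex-2-en-1-one
Product: 6 (4S,6R)-4-(tert-butyldimethylsilyloxy)-6-[(tert-butyldiphenylsilyloxy)methyl]-6-methylcyclohex-2-en-1-one
Conditions: TBDPSCl, imidazole, CH2Cl2, 0 °C to rt
Reagents that add atoms: tert-butyl(chloro)diphenylsilane CC(C)(C)[Si](Cl)(c1ccccc1)c1ccccc1
Why: Standard silylation of the primary neopentyl alcohol (silyl ether formation) blocks retro-aldol chemistry and gives a group that outlasts the later removal of the secondary TBS ether.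

Step 4
Reactants: 6 (4S,6R)-4-(tert-butyldimethylsilyloxy)-6-[(tert-butyldiphenylsilyloxy)methyl]-6-methylcyclohex-2-en-1-one
Product: 8 (4R,6R)-4-(tert-butyldimethylsilyloxy)-6-[(tert-butyldiphenylsilyloxy)methyl]-2,6-dimethylcyclohexan-1-one as a mixture of C2 epimers, via lithium enolate from conjugate reduction 7 (not isolated)
Conditions: LiBH(sec-Bu)3, THF, −78 °C; MeI, −78 to 0 °C
Reagents that add atoms: iodomethane CI
Why: Conjugate reduction of the β-unsubstituted enone by the hindered trialkylborohydride (1,2-attack is shielded by the adjacent quaternary carbon) should give the enolate regiospecifically, and its alkylation with iodomethane (reductive alkylation) installs the later C10 methyl at a centre that becomes trigonal in step 5.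

Step 5
Reactants: 8 (4R,6R)-4-(tert-butyldimethylsilyloxy)-6-[(tert-butyldiphenylsilyloxy)methyl]-2,6-dimethylcyclohexan-1-one
Product: 10 (4R,6R)-4-(tert-butyldimethylsilyloxy)-6-[(tert-butyldiphenylsilyloxy)methyl]-2,6-dimethylcyclohex-1-en-1-yl trifluoromethanesulfonate, via potassium enolate of the ketone 9 (not isolated)
Conditions: KN(SiMe3)2, THF, −78 °C; PhNTf2, −78 to 0 °C
Reagents that add atoms: N-phenylbis(trifluoromethanesulfonimide) O=S(=O)(N(c1ccccc1)S(=O)(=O)C(F)(F)F)C(F)(F)F
Why: The ketone has a single α-hydrogen because the other α-carbon is quaternary, so enolisation and O-sulfonylation with PhNTf2 (enol triflate formation) should give one tetrasubstituted enol triflate.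

Step 6
Reactants: 10 (4R,6R)-4-(tert-butyldimethylsilyloxy)-6-[(tert-butyldiphenylsilyloxy)methyl]-2,6-dimethylcyclohex-1-en-1-yl trifluoromethanesulfonate
Product: 11 (4R,6R)-6-[(tert-butyldiphenylsilyloxy)methyl]-4-hydroxy-2,6-dimethylcyclohex-1-en-1-yl trifluoromethanesulfonate
Conditions: camphorsulfonic acid (cat.), MeOH/CH2Cl2, 0 °C
Reagents that add atoms: none
Why: Acid-catalysed methanolysis should cleave the secondary TBS ether much faster than the primary neopentyl TBDPS ether (selective desilylation), freeing the C2 hydroxyl that will anchor the tether.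

Step 7
Reactants: 11 (4R,6R)-6-[(tert-butyldiphenylsilyloxy)methyl]-4-hydroxy-2,6-dimethylcyclohex-1-en-1-yl trifluoromethanesulfonate
Product: 12 (1R,5S)-5-[(tert-butyldiphenylsilyloxy)methyl]-3,5-dimethyl-4-vinylcyclohex-3-en-1-ol (ring A dienol; hydroxyl cis to the C5 methyl)
Conditions: tributyl(vinyl)stannane, Pd(PPh3)4 (cat.), LiCl, THF, 65 °C
Reagents that add atoms: tributyl(vinyl)stannane C=C[Sn](CCCC)(CCCC)CCCC
Why: Stille coupling of the hindered enol triflate with the vinylstannane under zerovalent palladium catalysis, assisted by chloride, should give the 1,3-diene without touching a stereocentre.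

Step 8
Reactants: 13 prop-1-ynylmagnesium bromide
Product: 15 diisopropyl prop-1-ynylboronate, via bromomagnesium triisopropoxy(prop-1-ynyl)borate 14 (not isolated)
Conditions: B(OiPr)3, Et2O, −78 °C; HCl in Et2O, −78 °C to rt
Reagents that add atoms: triisopropyl borate CC(C)OB(OC(C)C)OC(C)C
Why: Addition of the alkynyl Grignard reagent to the borate gives the ate complex and anhydrous HCl then removes one isopropoxide (standard preparation of alkynylboronic esters).

Step 9
Reactants: 16 4-bromofuran-2(5H)-one
Product: 17 4-vinylfuran-2(5H)-one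
Conditions: tributyl(vinyl)stannane, Pd(PPh3)4 (cat.), dioxane, 80 °C
Reagents that add atoms: tributyl(vinyl)stannane C=C[Sn](CCCC)(CCCC)CCCC
Why: Stille coupling at the β-bromo position of the butenolide (a vinylogous acyl bromide) under zerovalent palladium catalysis should give the 1,6-acceptor diene.

Step 10
Reactants: 12 (1R,5S)-5-[(tert-butyldiphenylsilyloxy)methyl]-3,5-dimethyl-4-vinylcyclohex-3-en-1-ol, 15 diisopropyl prop-1-ynylboronate, 17 4-vinylfuran-2(5H)-one
Product: 20 19-(tert-butyldiphenylsilyloxy)-2α-hydroxylabda-5,8,13-trien-15,16-olide, via mixed alkynylboronate of the dienol 18 (not isolated), via tricyclic oxaborinane boracycle 19 (not isolated)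
Conditions: 15, toluene, 4 Å molecular sieves, BHT, 60 °C, then 120 °C (sealed tube); then 17, [Rh(OH)(cod)]2 (3 mol %), dioxane/H2O 10:1, 50 °C; then Et3N, rt
Reagents that add atoms: none
Why: Proposed new method: the C2 hydroxyl exchanges one isopropoxy group of 15 to give mixed boronate 18, whose propynyl group then adds as the 2π partner across the C10=C5–C6=C7 diene in a thermal intramolecular Diels–Alder reaction (bonds C9–C10 and C8–C7), and the resulting cyclic alkenylboronate 19 is transmetalated to monovalent rhodium, adds 1,6 to the terminal CH2 of 17 (bond C9–C11) and is released by protonation, the amine then moving any β,γ-double bond of the lactone into conjugation. The closest known reaction types are the boron-tethered intramolecular Diels–Alder reaction of alkenylboronates with dienols, the one-pot Diels–Alder/cross-coupling use of alkynylboronates, and the rhodium-catalysed (Hayashi–Miyaura-type) 1,6-addition of alkenylboron reagents to 2,4-dienoates; new are the alkynylboron tether and the union of the three events in one flask. Ring B closes in the concerted [4+2] mode, and the temporary 1,2-oxaborinane ring (C10–C9–B–O–C2–C1) closes at the same time as the six-membered tether ring of a type 1 intramolecular Diels–Alder transition state. The one new stereocentre, quaternary C10, is controlled by C2: the axial C2–O–B link can reach C10 only from the α face, so C9 becomes α and the C10 methyl β. The step needs regioselectivity in the cycloaddition (boron-bearing carbon to C10, methyl-bearing carbon to C7), which the short tether enforces, and 1,6- rather than 1,4-addition to 17, which the fully substituted β-carbon of the butenolide secures; the B–O tether is destroyed in the coupling, so the C2 hydroxyl emerges free.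

Step 11
Reactants: 20 19-(tert-butyldiphenylsilyloxy)-2α-hydroxylabda-5,8,13-trien-15,16-olide
Product: 22 19-(tert-butyldiphenylsilyloxy)-2α,6α-dihydroxylabda-8,13-dien-15,16-olide, via 6α-boryl 5α-H adduct 21 (not isolated)
Conditions: BH3·THF (excess), THF, 0 °C; Me3NO, THF, 60 °C; aqueous work-up
Reagents that add atoms: trimethylamine N-oxide C[N+](C)(C)[O-]
Why: Hydroboration–oxidation: borane should add to the trisubstituted C5=C6 bond from the α face, away from the axial C10 methyl and the C4 silyloxymethyl group, with boron at the less substituted C6, so that syn addition sets 5α-H (trans ring fusion) and oxidation with retention gives 6α-OH, while the tetrasubstituted C8=C9 bond and the electron-poor butenolide react more slowly.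

Step 12
Reactants: 22 19-(tert-butyldiphenylsilyloxy)-2α,6α-dihydroxylabda-8,13-dien-15,16-olide
Product: 23 2α,6α,19-trihydroxylabda-8,13-dien-15,16-olide (target)
Conditions: HF·pyridine, THF, 0 °C to rt
Reagents that add atoms: none
Why: Fluoride-mediated desilylation under buffered acidic conditions removes the TBDPS ether without opening or isomerising the base-sensitive butenolide.

**Compound list**

1 | (S)-4-(tert-butyldimethylsilyloxy)cyclohex-2-en-1-one | O=C1C=C[C@@H](O[Si](C)(C)C(C)(C)C)CC1 | starting material
2 | lithium C6 dienolate of 1, lithium (S)-4-(tert-butyldimethylsilyloxy)cyclohexa-1,5-dien-1-olate | [Li]OC1=CC[C@H](O[Si](C)(C)C(C)(C)C)C=C1 | intermediate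
3 | (4S,6S)-4-(tert-butyldimethylsilyloxy)-6-methylcyclohex-2-en-1-one (methyl trans to the silyloxy group) | O=C1C=C[C@@H](O[Si](C)(C)C(C)(C)C)C[C@@H]1C | intermediate
4 | lithium dienolate of 3, lithium (S)-4-(tert-butyldimethylsilyloxy)-6-methylcyclohexa-1,5-dien-1-olate | [Li]OC1=C(C)C[C@H](O[Si](C)(C)C(C)(C)C)C=C1 | intermediate
5 | (4S,6R)-4-(tert-butyldimethylsilyloxy)-6-(hydroxymethyl)-6-methylcyclohex-2-en-1-one (hydroxymethyl trans to the silyloxy group) | O=C1C=C[C@@H](O[Si](C)(C)C(C)(C)C)C[C@]1(C)CO | intermediate
6 | (4S,6R)-4-(tert-butyldimethylsilyloxy)-6-[(tert-butyldiphenylsilyloxy)methyl]-6-methylcyclohex-2-en-1-one | O=C1C=C[C@@H](O[Si](C)(C)C(C)(C)C)C[C@]1(C)CO[Si](c1ccccc1)(c1ccccc1)C(C)(C)C | intermediate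
7 | lithium enolate (C1=C2) of the saturated ketone formed from 6 by conjugate reduction | [Li]OC1=CC[C@@H](O[Si](C)(C)C(C)(C)C)C[C@]1(C)CO[Si](c1ccccc1)(c1ccccc1)C(C)(C)C | intermediate
8 | (4R,6R)-4-(tert-butyldimethylsilyloxy)-6-[(tert-butyldiphenylsilyloxy)methyl]-2,6-dimethylcyclohexan-1-one (both C2 epimers) | O=C1C(C)C[C@@H](O[Si](C)(C)C(C)(C)C)C[C@]1(C)CO[Si](c1ccccc1)(c1ccccc1)C(C)(C)C | intermediate
9 | potassium enolate (C1=C2) of 8 | [K]OC1=C(C)C[C@@H](O[Si](C)(C)C(C)(C)C)C[C@]1(C)CO[Si](c1ccccc1)(c1ccccc1)C(C)(C)C | intermediate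
10 | (4R,6R)-4-(tert-butyldimethylsilyloxy)-6-[(tert-butyldiphenylsilyloxy)methyl]-2,6-dimethylcyclohex-1-en-1-yl trifluoromethanesulfonate | FC(F)(F)S(=O)(=O)OC1=C(C)C[C@@H](O[Si](C)(C)C(C)(C)C)C[C@]1(C)CO[Si](c1ccccc1)(c1ccccc1)C(C)(C)C | intermediate
11 | (4R,6R)-6-[(tert-butyldiphenylsilyloxy)methyl]-4-hydroxy-2,6-dimethylcyclohex-1-en-1-yl trifluoromethanesulfonate | FC(F)(F)S(=O)(=O)OC1=C(C)C[C@@H](O)C[C@]1(C)CO[Si](c1ccccc1)(c1ccccc1)C(C)(C)C | intermediate
12 | (1R,5S)-5-[(tert-butyldiphenylsilyloxy)methyl]-3,5-dimethyl-4-vinylcyclohex-3-en-1-ol (ring A dienol; hydroxyl cis to the C5 methyl, trans to the silyloxymethyl group) | C=CC1=C(C)C[C@@H](O)C[C@]1(C)CO[Si](c1ccccc1)(c1ccccc1)C(C)(C)C | intermediate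
13 | prop-1-ynylmagnesium bromide | CC#C[Mg]Br | starting material
14 | bromomagnesium triisopropoxy(prop-1-ynyl)borate | CC#C[B-](OC(C)C)(OC(C)C)OC(C)C.[Mg+]Br | intermediate
15 | diisopropyl prop-1-ynylboronate | CC#CB(OC(C)C)OC(C)C | intermediate
16 | 4-bromofuran-2(5H)-one | BrC1=CC(=O)OC1 | starting material
17 | 4-vinylfuran-2(5H)-one | C=CC1=CC(=O)OC1 | intermediate
18 | mixed boronate: dienol 12 bound through its C2 oxygen to B(O-isopropyl)(prop-1-ynyl) | C=CC1=C(C)C[C@@H](OB(OC(C)C)C#CC)C[C@]1(C)CO[Si](c1ccccc1)(c1ccccc1)C(C)(C)C | intermediate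
19 | boracycle: 19-(tert-butyldiphenylsilyloxy)drima-5,8-diene core lacking C11, with a B-isopropoxy 1,2-oxaborinane spanning the 2α-oxygen and C9 (10β-methyl) | CC1=C2B(OC(C)C)O[C@@H]3C[C@@]2(C)C(=CC1)[C@@](C)(CO[Si](c1ccccc1)(c1ccccc1)C(C)(C)C)C3 | intermediate
20 | 19-(tert-butyldiphenylsilyloxy)-2α-hydroxylabda-5,8,13-trien-15,16-olide | CC1=C(CCC2=CC(=O)OC2)[C@@]2(C)C[C@@H](O)C[C@](C)(CO[Si](c3ccccc3)(c3ccccc3)C(C)(C)C)C2=CC1 | intermediate
21 | 6α-boryl adduct of 20 with 5α-H (drawn as the C6–BH2 species) | CC1=C(CCC2=CC(=O)OC2)[C@@]2(C)C[C@@H](O)C[C@](C)(CO[Si](c3ccccc3)(c3ccccc3)C(C)(C)C)[C@@H]2[C@@H](B)C1 | intermediate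
22 | 19-(tert-butyldiphenylsilyloxy)-2α,6α-dihydroxylabda-8,13-dien-15,16-olide | CC1=C(CCC2=CC(=O)OC2)[C@@]2(C)C[C@@H](O)C[C@](C)(CO[Si](c3ccccc3)(c3ccccc3)C(C)(C)C)[C@@H]2[C@@H](O)C1 | intermediate
23 | 2α,6α,19-trihydroxylabda-8,13-dien-15,16-olide (CNP0387838.1) | CC1=C(CCC2=CC(=O)OC2)[C@@]2(C)C[C@@H](O)C[C@](C)(CO)[C@@H]2[C@@H](O)C1 | target

**Step count and risks**

Total step count: 12. Longest linear sequence: 10 (steps 1–7, 10, 11, 12).

Steps most likely to fail:

Step 10 (carries the label "Proposed new method:"). The cycloaddition at the fully substituted diene terminus may be too slow, so that a 1,5-hydrogen shift of the diene competes, and protodeboronation may outrun transmetalation at the hindered C9–boron bond. The fallback sets out from dienol 12 and comes back at 20; it changes the tether element to silicon and splits the union into known operations. Silylation of 12 with chlorodiisopropyl(prop-1-ynyl)silane and imidazole gives the alkynylsilyl ether F1. A thermal silicon-tethered intramolecular Diels–Alder reaction gives the oxasilacycle F2. Iododesilylation (N-iodosuccinimide, then HF·pyridine to free the C2 hydroxyl) gives the C9 alkenyl iodide F3. Appel iodination of 4-(2-hydroxyethyl)furan-2(5H)-one gives 4-(2-iodoethyl)furan-2(5H)-one F4, and zinc insertion gives the alkylzinc iodide F5. Negishi coupling of F3 and F5 (Pd(dppf)Cl2, THF) returns to 20.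

Step 11. Chemoselectivity may be lost through hydroboration of the tetrasubstituted ring B alkene or reduction of the butenolide by borane. The fallback sets out from 20 and comes back at 22; the butenolide is taken out of play as a furan. Reduction of 20 with i-Bu2AlH at −78 °C and acidic work-up (lactol dehydration) gives the 3-substituted furan F6. Hydroboration–oxidation as in step 11 gives the 6α-alcohol F7. Photo-oxygenation (O2, rose bengal, iPr2NEt, −78 °C) gives the γ-hydroxybutenolide F8, and NaBH4 reduction closes the butenolide again to give 22.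

Step 2. Retro-aldol loss of formaldehyde and erosion of facial selectivity in the quaternisation are possible. The fallback sets out from 3 and comes back at 5; the aldol step is replaced by an enolate alkylation that cannot revert. The lithium dienolate of 3 is alkylated with (4-methoxybenzyloxy)methyl chloride to give the 4-methoxybenzyl ether F9, and oxidative debenzylation (DDQ, wet CH2Cl2) gives 5.

Further compounds
F1 | step 10 | diisopropyl(prop-1-ynyl)silyl ether of dienol 12 (silicon on the C2 oxygen) | C=CC1=C(C)C[C@@H](O[Si](C(C)C)(C(C)C)C#CC)C[C@]1(C)CO[Si](c1ccccc1)(c1ccccc1)C(C)(C)C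
F2 | step 10 | oxasilacycle: silicon analogue of 19 with a Si,Si-diisopropyl 1,2-oxasilinane spanning the 2α-oxygen and C9 | CC1=C2[Si](C(C)C)(C(C)C)O[C@@H]3C[C@@]2(C)C(=CC1)[C@@](C)(CO[Si](c1ccccc1)(c1ccccc1)C(C)(C)C)C3
F3 | step 10 | C9 alkenyl iodide: 19-(tert-butyldiphenylsilyloxy)-9-iododrima-5,8-dien-2α-ol lacking C11 | CC1=C(I)[C@@]2(C)C[C@@H](O)C[C@](C)(CO[Si](c3ccccc3)(c3ccccc3)C(C)(C)C)C2=CC1
F4 | step 10 | 4-(2-iodoethyl)furan-2(5H)-one | ICCC1=CC(=O)OC1
F5 | step 10 | [2-(5-oxo-2,5-dihydrofuran-3-yl)ethyl]zinc iodide | I[Zn]CCC1=CC(=O)OC1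
F6 | step 11 | 19-(tert-butyldiphenylsilyloxy)-15,16-epoxylabda-5,8,13(16),14-tetraen-2α-ol (3-furyl analogue of 20) | CC1=C(CCc2ccoc2)[C@@]2(C)C[C@@H](O)C[C@](C)(CO[Si](c3ccccc3)(c3ccccc3)C(C)(C)C)C2=CC1
F7 | step 11 | 19-(tert-butyldiphenylsilyloxy)-15,16-epoxylabda-8,13(16),14-triene-2α,6α-diol (3-furyl analogue of 22) | CC1=C(CCc2ccoc2)[C@@]2(C)C[C@@H](O)C[C@](C)(CO[Si](c3ccccc3)(c3ccccc3)C(C)(C)C)[C@@H]2[C@@H](O)C1
F8 | step 11 | 19-(tert-butyldiphenylsilyloxy)-2α,6α,16-trihydroxylabda-8,13-dien-15,16-olide (γ-hydroxybutenolide, both C16 epimers) | CC1=C(CCC2=CC(=O)OC2O)[C@@]2(C)C[C@@H](O)C[C@](C)(CO[Si](c3ccccc3)(c3ccccc3)C(C)(C)C)[C@@H]2[C@@H](O)C1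
F9 | step 2 | (4S,6R)-4-(tert-butyldimethylsilyloxy)-6-[(4-methoxybenzyloxy)methyl]-6-methylcyclohex-2-en-1-one | O=C1C=C[C@@H](O[Si](C)(C)C(C)(C)C)C[C@]1(C)COCc1ccc(OC)cc1
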